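**Retrosynthetic overview**
- Target 13 is reached from the tris-silyl depside 10 by desilylation, methylation of the only unchelated phenol (ring A 4-OH) and deallylation.
- 10 is opened by an Alder–Rickert benzannulation: ring A is grown on the ring B aryl ynoate (7, silylated in the flask to 8) from diene 3, making ring A bonds C1–C2 and C5–C6 with loss of ethylene, so the hindered depside ester never has to be made by esterification.
- Feature exploited: in ring A the hydroxyl (C2), chlorine (C3), methoxy oxygen (C4) and the lone ring hydrogen (C5) sit on four adjacent carbons, the substitution of a 2-chloro-1,3-dioxygenated cyclohexa-1,3-diene. The remaining pair C1 (acyl) and C6 (pentyl) maps onto the triple bond of an oct-2-ynoate.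
- 7 comes from olivetolic acid 4 by allyl esterification and 4-O-acylation with oct-2-ynoic acid 6; 3 comes from 2-chlorocyclohexane-1,3-dione 1 by double O-silylation.
- Ring order: ring B is bought intact; ring A is the only ring formed (step 4).

Key step: step 4

Remark on the chemistry: a free phenol would be expected to protodesilylate dienol ether 3 at 150 °C. The chelated ring B hydroxyl of 7 is therefore capped as its trimethylsilyl ether in the flask before the cycloaddition, and all silyl groups are removed together in step 5. Compounds 1, 4 and 6 are taken as purchasable.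

**Step 1**
Reactants: 1 2-chlorocyclohexane-1,3-dione
Product: 3 2-chloro-1,3-bis(trimethylsilyloxy)cyclohexa-1,3-diene, via 2-chloro-3-(trimethylsilyloxy)cyclohex-2-en-1-one 2 (not isolated)
Conditions: TMSOTf (2.3 equiv), Et3N (2.6 equiv), Et2O, 0 °C to rt; decant from the ammonium salt, concentrate, bulb-to-bulb distillation, store under Ar
Reagents that add atoms: trimethylsilyl trifluoromethanesulfonate, C[Si](C)(C)OS(=O)(=O)C(F)(F)F
Why: Soft enolisation (silyl enol ether formation of a 1,3-diketone) silylates the enol oxygen first and then, after O-silyl activation of the vinylogous ester 2 and deprotonation at the neighbouring CH2, the second oxygen; because 1 is symmetric, deprotonation on either side should give the same conjugated diene with chlorine on the central carbon.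

**Step 2**
Reactants: 4 olivetolic acid (2,4-dihydroxy-6-pentylbenzoic acid)
Product: 5 allyl 2,4-dihydroxy-6-pentylbenzoate
Conditions: allyl bromide (1.05 equiv), KHCO3 (1.2 equiv), DMF, rt
Reagents that add atoms: allyl bromide, C=CCBr
Why: Carboxylate O-alkylation (SN2) under bicarbonate, which deprotonates the carboxylic acid but not the phenols, run at room temperature so that the salicylic-type acid does not decarboxylate.

**Step 3**
Reactants: 5 allyl 2,4-dihydroxy-6-pentylbenzoate; 6 oct-2-ynoic acid
Product: 7 allyl 2-hydroxy-4-(oct-2-ynoyloxy)-6-pentylbenzoate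
Conditions: DCC (1.05 equiv), DMAP (5 mol %), CH2Cl2, 0 °C to rt
Reagents that add atoms: none
Why: Steglich esterification should acylate only the 4-hydroxyl, the one phenol that is unhindered and not hydrogen-bonded to the allyl ester carbonyl; DMAP is kept catalytic and the temperature low so that neither DMAP nor phenol adds in conjugate fashion to the ynoate.

**Step 4**
Reactants: 7 allyl 2-hydroxy-4-(oct-2-ynoyloxy)-6-pentylbenzoate; 3 2-chloro-1,3-bis(trimethylsilyloxy)cyclohexa-1,3-diene
Product: 10 allyl 4-[3-chloro-6-pentyl-2,4-bis(trimethylsilyloxy)benzoyloxy]-6-pentyl-2-(trimethylsilyloxy)benzoate, via ring B trimethylsilyl ether 8 (not isolated), via bicyclo[2.2.2]octadiene cycloadduct 9 (not isolated)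
Conditions: BSA (1.5 equiv), toluene, 60 °C, then evaporate under vacuum; 3 (3 equiv), neat, 150 °C, Ar, 24–48 h; strip excess diene under vacuum and carry crude 10 forward
Reagents that add atoms: N,O-bis(trimethylsilyl)acetamide, CC(=N[Si](C)(C)C)O[Si](C)(C)C
Why: BSA first converts the chelated ring B phenol into silyl ether 8, so that no acidic proton is left to protodesilylate the diene. Electron-rich diene 3 then adds to the electron-poor triple bond of 8 in a thermal, normal-electron-demand, concerted but asynchronous [4+2] cycloaddition, and adduct 9 expels its CH2–CH2 bridge as ethylene by retro-[4+2], driven by aromatisation; this is the Alder–Rickert synthesis of resorcylates from 1,3-bis(silyloxy)cyclohexa-1,3-dienes and alkynoates. Ring A is closed intermolecularly by forming C1–C2 and C5–C6 in the cycloaddition, four of its carbons coming from the diene and two from the alkyne. The two bridgehead stereocentres of 9 are transient and vanish on aromatisation, so no stereocentre has to be controlled. The step needs the orientation in which the ester-bearing alkyne carbon joins the silyloxy-bearing diene terminus; the largest HOMO coefficient lies on the unsubstituted terminus (beta carbon of a silyl enol ether) and the largest LUMO coefficient on the pentyl-bearing beta carbon of the ynoate, so these two carbons should bond first. The chlorine on the central diene carbon is expected to lower the diene reactivity somewhat, which is offset by the aryl ester (a better acceptor than an alkyl ynoate), excess diene and 150 °C.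

**Step 5**
Reactants: 10 allyl 4-[3-chloro-6-pentyl-2,4-bis(trimethylsilyloxy)benzoyloxy]-6-pentyl-2-(trimethylsilyloxy)benzoate
Product: 11 allyl 4-(3-chloro-2,4-dihydroxy-6-pentylbenzoyloxy)-2-hydroxy-6-pentylbenzoate
Conditions: 1 M aq HCl, THF, 0 °C to rt
Reagents that add atoms: none
Why: Aryl trimethylsilyl ethers are hydrolysed by dilute aqueous acid at room temperature, conditions under which the allyl ester and the hindered depside ester should survive, while leftover diene is hydrolysed to dione 1 and separated on chromatography.

**Step 6**
Reactants: 11 allyl 4-(3-chloro-2,4-dihydroxy-6-pentylbenzoyloxy)-2-hydroxy-6-pentylbenzoate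
Product: 12 allyl 4-(3-chloro-2-hydroxy-4-methoxy-6-pentylbenzoyloxy)-2-hydroxy-6-pentylbenzoate
Conditions: MeI (1.1 equiv), K2CO3 (1.05 equiv), acetone, rt
Reagents that add atoms: iodomethane, CI
Why: Williamson O-methylation under limiting weak base; the ring A 4-hydroxyl (para to the ester carbonyl, ortho to chlorine) is the most acidic phenol and the only one not locked in a hydrogen bond to an ester carbonyl, so it should be methylated selectively, as in the 4-O-alkylation of 2,4-dihydroxybenzoates.

**Step 7**
Reactants: 12 allyl 4-(3-chloro-2-hydroxy-4-methoxy-6-pentylbenzoyloxy)-2-hydroxy-6-pentylbenzoate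
Product: 13 4-(3-chloro-2-hydroxy-4-methoxy-6-pentylbenzoyloxy)-2-hydroxy-6-pentylbenzoic acid (CNP0310773.0)
Conditions: Pd(PPh3)4 (5 mol %), N-methylaniline (3 equiv), THF, rt; dilute HCl work-up
Reagents that add atoms: none
Why: Tsuji–Trost deallylation, in which zerovalent palladium ionises the allyl ester to a π-allyl complex and N-methylaniline traps the allyl group; a weakly nucleophilic aromatic amine is used as the scavenger so that the depside aryl ester is not aminolysed, and the aryl chloride should not undergo oxidative addition with Pd(PPh3)4 at room temperature.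

**Compound list**
1 | 2-chlorocyclohexane-1,3-dione | O=C1CCCC(=O)C1Cl | starting material
2 | 2-chloro-3-(trimethylsilyloxy)cyclohex-2-en-1-one | O=C1CCCC(O[Si](C)(C)C)=C1Cl | intermediate
3 | 2-chloro-1,3-bis(trimethylsilyloxy)cyclohexa-1,3-diene | C[Si](C)(C)OC1=CCCC(O[Si](C)(C)C)=C1Cl | intermediate
4 | olivetolic acid (2,4-dihydroxy-6-pentylbenzoic acid) | CCCCCc1cc(O)cc(O)c1C(=O)O | starting material
5 | allyl 2,4-dihydroxy-6-pentylbenzoate | CCCCCc1cc(O)cc(O)c1C(=O)OCC=C | intermediate
6 | oct-2-ynoic acid | CCCCCC#CC(=O)O | starting material
7 | allyl 2-hydroxy-4-(oct-2-ynoyloxy)-6-pentylbenzoate | CCCCCC#CC(=O)Oc1cc(O)c(C(=O)OCC=C)c(CCCCC)c1 | intermediate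
8 | allyl 4-(oct-2-ynoyloxy)-6-pentyl-2-(trimethylsilyloxy)benzoate | CCCCCC#CC(=O)Oc1cc(O[Si](C)(C)C)c(C(=O)OCC=C)c(CCCCC)c1 | intermediate
9 | allyl 4-{[6-chloro-3-pentyl-1,5-bis(trimethylsilyloxy)bicyclo[2.2.2]octa-2,5-dien-2-yl]carbonyloxy}-6-pentyl-2-(trimethylsilyloxy)benzoate (racemic, transient) | C[Si](C)(C)OC12CCC(C(O[Si](C)(C)C)=C1Cl)C(CCCCC)=C2C(=O)Oc1cc(O[Si](C)(C)C)c(C(=O)OCC=C)c(CCCCC)c1 | intermediate
10 | allyl 4-[3-chloro-6-pentyl-2,4-bis(trimethylsilyloxy)benzoyloxy]-6-pentyl-2-(trimethylsilyloxy)benzoate | CCCCCc1cc(O[Si](C)(C)C)c(Cl)c(O[Si](C)(C)C)c1C(=O)Oc1cc(O[Si](C)(C)C)c(C(=O)OCC=C)c(CCCCC)c1 | intermediate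
11 | allyl 4-(3-chloro-2,4-dihydroxy-6-pentylbenzoyloxy)-2-hydroxy-6-pentylbenzoate | CCCCCc1cc(O)c(Cl)c(O)c1C(=O)Oc1cc(O)c(C(=O)OCC=C)c(CCCCC)c1 | intermediate
12 | allyl 4-(3-chloro-2-hydroxy-4-methoxy-6-pentylbenzoyloxy)-2-hydroxy-6-pentylbenzoate | CCCCCc1cc(OC)c(Cl)c(O)c1C(=O)Oc1cc(O)c(C(=O)OCC=C)c(CCCCC)c1 | intermediate
13 | 4-(3-chloro-2-hydroxy-4-methoxy-6-pentylbenzoyloxy)-2-hydroxy-6-pentylbenzoic acid | CCCCCc1cc(OC(=O)c2c(CCCCC)cc(OC)c(Cl)c2O)cc(O)c1C(=O)O | target

**Step count**
Total: 7 steps. Longest linear sequence: 6 steps (4 → 5 → 7 → 10 → 11 → 12 → 13, steps 2 to 7); the diene arm is one step.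

**Steps most likely to fail**

Step 4. The chlorine on the central diene carbon may slow the cycloaddition so far that silyl transfer, thermal decay of the aryl ynoate or addition in the wrong orientation competes with ring formation. The fallback sets out from diene 3 and comes back to the route at 12; it builds ring A on a simple, robust dienophile and joins the two rings afterwards. Diene 3 would be heated neat at 160–180 °C with excess commercial methyl oct-2-ynoate (CCCCCC#CC(=O)OC). This should give the cycloadduct methyl 6-chloro-3-pentyl-1,5-bis(trimethylsilyloxy)bicyclo[2.2.2]octa-2,5-diene-2-carboxylate F1, which on loss of ethylene becomes the arene methyl 3-chloro-6-pentyl-2,4-bis(trimethylsilyloxy)benzoate F2. Dilute HCl in THF would then give methyl 3-chloro-2,4-dihydroxy-6-pentylbenzoate F3. MeI and K2CO3 in acetone would methylate the unchelated 4-hydroxyl to give methyl 3-chloro-2-hydroxy-4-methoxy-6-pentylbenzoate F4. KOH in aqueous DMSO at 80 °C would saponify this ester to 3-chloro-2-hydroxy-4-methoxy-6-pentylbenzoic acid F5. Acid F5 would finally be condensed with the unchelated 4-hydroxyl of phenol 5 using trifluoroacetic anhydride in toluene at rt (classical depside esterification through the mixed anhydride), which reaches 12.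

Step 6. A chelated hydroxyl may be methylated as well, or the phenoxide may cleave or transesterify the depside ester. The fallback sets out from 11 and comes back to the route at 12. It uses a Mitsunobu methylation (MeOH, PPh3, DIAD, THF, 0 °C), in which no phenoxide is generated and only a phenol acidic enough to protonate the betaine is alkylated. No compound outside the compound list is made on this path.

Step 1. The second enolisation may stay incomplete, or the diene may hydrolyse during isolation. The fallback sets out from 1 and comes back to the route at 3. Enone 2 would be made with TMSCl and Et3N and isolated, then deprotonated with lithium diisopropylamide, LiN(iPr)2, in THF at −78 °C (hard, kinetic enolisation at the CH2 next to the carbonyl) and quenched with TMSCl; 3 would be used crude without distillation. No compound outside the compound list is made on this path.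

**Further compounds**
F1 | step 4 | methyl 6-chloro-3-pentyl-1,5-bis(trimethylsilyloxy)bicyclo[2.2.2]octa-2,5-diene-2-carboxylate (racemic, transient) | CCCCCC1=C(C(=O)OC)C2(O[Si](C)(C)C)CCC1C(O[Si](C)(C)C)=C2Cl
F2 | step 4 | methyl 3-chloro-6-pentyl-2,4-bis(trimethylsilyloxy)benzoate | CCCCCc1cc(O[Si](C)(C)C)c(Cl)c(O[Si](C)(C)C)c1C(=O)OC
F3 | step 4 | methyl 3-chloro-2,4-dihydroxy-6-pentylbenzoate | CCCCCc1cc(O)c(Cl)c(O)c1C(=O)OC
F4 | step 4 | methyl 3-chloro-2-hydroxy-4-methoxy-6-pentylbenzoate | CCCCCc1cc(OC)c(Cl)c(O)c1C(=O)OC
F5 | step 4 | 3-chloro-2-hydroxy-4-methoxy-6-pentylbenzoic acid | CCCCCc1cc(OC)c(Cl)c(O)c1C(=O)O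
F0 | step 6 | none | none
F0 | step 1 | none | none
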